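The readings stem from a simulated flask for substances that don't exist, noise included.

The rate constants are hidden, so I start from what stands apart from them, the partner balance.

in all of them: substrate 0.33 M (fed, over 30 s)
- west: partner 0.60 equiv; run made earlier
- south-east: partner 3.4 equiv; run made earlier
- midnight: partner 1.20 equiv; time 40 min
- winter: partner 3.00 equiv; time 40 min
- spring: partner 0.500 equiv; time 40 min

| run | time / min | mono adduct / % | substrate / % |
|---|---|---|---|
| west | 2.50 | 17.6 | 45.1 |
| west | 8.00 | 16.0 | 45.8 |
| west | 12.0 | 16.9 | 44.9 |
| west | 20.0 | 16.0 | 44.3 |
| south-east | 5.00 | 0 | 0.8 |
| south-east | 10.0 | 0 | 0 |
| south-east | 15.0 | 0.1 | 0.6 |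
| south-east | 20.0 | 0.2 | 0.7 |

(readings scatter by 0.5 percentage points)

1. which of these holds the largest part of the substrate at the end of midnight (other mono adduct / double product / substrate / mono adduct)
2. which of these holds the largest part of the substrate at the end of winter (other mono adduct / double product / substrate / mono adduct)
3. which of these holds the largest part of the substrate at the end of spring (other mono adduct / double product / substrate / mono adduct)
4. amount of mono adduct at the end of spring, in percent of the substrate charged

The west readings are flat from 2.50 min on, and I assume this flask has stopped with its 0.60 equiv of partner spent, which makes partner the limiting reagent. Substrate stands there at 45.0%, so 55.0% is lost on 0.60 equiv of partner. I carry the partner price, the equivalents of partner spent per equivalent of substrate lost once the flask has stopped: 1.09 equiv.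

At that price, spring's 0.500 equiv buys a loss of 45.8%, which leaves 54.2% substrate. West keeps 30.2% of its lost substrate as mono adduct, so my spring figure is 13.8%. My objection is that the price is an average over the run, and the part above one is a correction for second additions that may change with the charge. Spring lies close to west, so I let the figure stand, loosely.

Midnight is harder. There 1.20 equiv at the west price would buy 110%, more than the charge, so if the partner is spent in midnight too, the price there rises to at least 1.20 equiv. Any substrate that survives raises it further, and that partner goes into second additions. I can't reckon the survival, but west held 45.0% of substrate beside its adducts, so I lean to double product. For winter I follow south-east, which reads 0.8% substrate and 0% mono adduct at 5.00 min, and I expect double product.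

The forecast differs on midnight: it says other mono adduct, on “substrate is gone”. For winter it gives double product, for spring substrate, and 14.5% of mono adduct in spring.

    partner + other mono adduct → double product (k = 0.0420 M⁻¹ s⁻¹)
    substrate + partner → other mono adduct (k = 0.0110 M⁻¹ s⁻¹)
    partner + mono adduct → double product (k = 0.210 M⁻¹ s⁻¹)
    mono adduct ⇌ isomer of the product (K = 0.250, k = 0.00330 s⁻¹)
    substrate ⇌ dormant form (K = 0.270, k = 0.00420 s⁻¹)
    substrate + partner → mono adduct (k = 0.0990 M⁻¹ s⁻¹)

Spring gives 16.3% of mono adduct. Midnight holds 48.7% double product beside 5.04% other mono adduct and 22.6% substrate, so its answer is double product. The price on these results is 1.55 equiv at midnight and 0.995 equiv at spring, below the west reading, and spring's loss includes 13.4% dormant form.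

On the neighbour of spring with 0.120 equiv of partner, the west price buys a loss of 11.0%, leaving 89.0% substrate. The computed flask holds 70.2% substrate, less than that figure, beside 19.0% dormant form.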